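18.2 is the number I start from: the starting material charged over the catalyst charged in Sunday's and Friday's flasks, so it is how many times each catalyst must turn over to use up the charge. That ratio is a ceiling on the count I reckon with below.

| flask | starting material | coupling partner | free catalyst | temperature | remark | time |
|---|---|---|---|---|---|---|
| teal | 0.020 M | 0.080 M | 0.74 mM | 105 °C | run made earlier |  |
| grey | 0.020 M | 0.080 M | 1.7 mM | 122 °C | run made earlier |  |
| blue | 0.030 M | 0.080 M | 1.1 mM | 105 °C | run made earlier |  |
| Sunday's | 0.020 M | 0.0800 M | 1.1 mM | 110 °C |  | 40 h |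
| Friday's | 0.020 M | 0.0800 M | 1.1 mM | 135 °C |  | 40 h |

- teal (time / h: target / %, starting material / %): 1.33: 0, 96.1; 4.00: 0, 95.9; 6.00: 0.5, 95.8; 10.0: 2.3, 94.7; 15.0: 4.2, 92.9; 20.0: 5.1, 91.2; 25.0: 7.3, 89.3
- grey (time / h: target / %, starting material / %): 0.667: 0.6, 91.0; 2.00: 3.4, 88.7; 3.00: 6.2, 86.6; 6.00: 16.4, 76.8; 8.00: 21.3, 70.2; 12.0: 33.0, 59.3; 15.0: 39.6, 49.7
- blue (time / h: target / %, starting material / %): 2.00: 0, 97.0; 4.00: 0.1, 96.1; 6.00: 0.3, 95.3; 12.0: 3.0, 93.0; 25.0: 7.5, 90.1

(readings scatter by 0.5 percentage points)



* which of the two there is more of at the end, Sunday's (side product / target)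
* which of the two there is more of at the end, Friday's (side product / target)
* final target, as a percentage of the starting material charged, in Sunday's
* final target, as a percentage of the starting material charged, in Friday's

My bench rule is to read target as turnovers per catalyst charged. At 25.0 h the teal run reads 1.97, and the blue run, with 0.030 M of starting material against 0.020 M, reads 2.05 at 25.0 h. These two readings sit together, but the blue run differs from the teal run in both amounts, starting material by a factor of 1.50 and catalyst by a factor of 1.49, so this pair cannot separate them. I therefore assume the zero-order case, which these two readings do not prove: a rate proportional to the catalyst charged and independent of the starting material.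

From 10.0 h on, the teal run gives 0.0901 h⁻¹ and its line meets zero at a lag of 3.10 h. From 6.00 h on, the grey run gives 0.303 h⁻¹. Interpolating the logarithm of the rate in temperature gives 0.129 h⁻¹ at 110 °C.

I keep the lag, so Sunday's flask reaches a turnover count, the turnover number at the end of the run, 4.75. That is 26.1% target by my reckoning, and the count lies below the ceiling.

The border shows at 135 °C. Extrapolating beyond the runs gives 0.767 h⁻¹, hence a count of 28.3, which is above the ceiling. So for Friday's flask the count stops being a yield, and I give no target figure from it.

The forecast says target and 27% for Sunday's, target and 80% for Friday's, where "starting material is consumed within about 20 h".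

Sunday's gives 27.3% target against 1.02% side product. Friday's gives 38.4% target against 61.3% side product, 42 percentage points below the forecast's target. Friday's flask held 59.3% target at 20.0 h and 38.4% at 40.0 h, while its side product went from 25.6% to 61.3%. Read back as counts, Sunday's target is 4.96 turnovers against my 4.75, and Friday's target and side product together are 18.1 against the ceiling of 18.2.

    starting material + free catalyst → catalyst intermediate A (k = 2.73 L mol⁻¹ min⁻¹, Ea = 53.0 kJ mol⁻¹)
    catalyst intermediate A ⇌ catalyst intermediate B (K = 0.520, k = 0.0196 min⁻¹, Ea = 113 kJ mol⁻¹, ΔH = 17.0 kJ mol⁻¹)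
    coupling partner + catalyst intermediate B → catalyst intermediate C (k = 0.222 L mol⁻¹ min⁻¹, Ea = 89.0 kJ mol⁻¹)
    catalyst intermediate C ⇌ catalyst intermediate D (K = 84.0, k = 0.0151 min⁻¹, Ea = 104 kJ mol⁻¹, ΔH = −56.0 kJ mol⁻¹)
    catalyst intermediate D → by-product + catalyst intermediate E (k = 0.0157 min⁻¹, Ea = 129 kJ mol⁻¹)
    catalyst intermediate E ⇌ free catalyst + target (K = 0.0592 M, k = 0.0169 min⁻¹, Ea = 104 kJ mol⁻¹, ΔH = 29.0 kJ mol⁻¹)
    target + by-product → side product (k = 0.00845 L mol⁻¹ min⁻¹, Ea = 100 kJ mol⁻¹)
    2 free catalyst → spent catalyst (k = 0.166 L mol⁻¹ min⁻¹, Ea = 97.0 kJ mol⁻¹)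
    (constants at 110 °C)

The neighbour is Sunday's flask with 0.012 M of starting material, whose ceiling is 10.9. The count of 4.75 stays below that ceiling and gives 43.5% target; the computed flask gives 43.0%.

(The readings come from a simulation for substances that don't exist.)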